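(Its constants are invented; the run is a simulation.)

At early times, the meeting opened with the view that starting material, at the charged amounts, has a half-life of 26 h by the route to first product and 41 h by the route to other mono adduct, while first product has a shorter one of 21 h against reagent, so its loss could not be set aside.

common to all: starting material 1.0 M
- cedar: reagent 1.10 M; a single well-mixed tank run continuously and read at steady state, 20 h in it on average
- maple: reagent 1.10 M; everything together in a closed stirred flask, run for 20 h; time 20 h
- ash: reagent 1.10 M; one stirred flow tank at steady state, fed with the mixture as stated, mean residence time 60.0 h
- larch: reagent 1.10 M (fed, over 16.0 h); all but reagent at the start; reagent goes in evenly over 16.0 h, the run ends at 20 h; time 20 h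

    starting material + reagent → first product (k1 = 6.69 × 10⁻⁶ L mol⁻¹ s⁻¹)
    starting material + reagent → other mono adduct (k2 = 4.25 × 10⁻⁶ L mol⁻¹ s⁻¹)
    reagent + first product → bis adduct (k3 = 8.25 × 10⁻⁶ L mol⁻¹ s⁻¹)
    reagent + other mono adduct → bis adduct (k4 = 1.85 × 10⁻⁵ L mol⁻¹ s⁻¹)

1. the set-up with the highest amount of first product at the outlet or at the end, in percent of the starting material put in ("none" if the first two lie within 2 percentage points) (cedar / maple / ash / larch / none)
2. amount of first product at the outlet or at the end, in percent of the starting material put in, cedar
3. amount of first product at the outlet or at the end, in percent of the starting material put in, maple
4. amount of first product at the outlet or at the end, in percent of the starting material put in, ash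
5. amount of first product at the outlet or at the end, in percent of the starting material put in, larch

- the stated concentrations are those of everything mixed, before any reaction; amounts are the same in each set-up
- the feed brings no volume worth counting
- run time (maple): 20 h

I, keeping the minutes, argued that the steps making and consuming first product each use one reagent, so in maple and larch, where nothing leaves the vessel, reagent cancels from their ratio, and first product, as a fraction m of the starting material charged, follows the fraction a of starting material left. It grows while m/a stands below the standstill ratio S, the constant making first product over the constant consuming it, a selectivity factor, 0.811. With n, the constant consuming first product over the sum of the two constants consuming starting material, 0.754, and C, the first constant over that sum less the consuming constant, 2.49, the curve is m = C(a^n − a), and it peaks at a = 31.7% with m = 25.7%.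

For maple, I reported, reagent held at its charge would bring a to 42.0%, but reagent falls, so I took a mean of 0.810 M, which gives a = 52.8% and m = 22.3%. Larch, I added, gets 0.600 of maple's reagent-time before any consumption, so it should stand earlier on the same rising curve. The curve does not cover the two tanks.

The author of the forecast then put maple first, giving cedar 14.9%, maple 21.7%, ash 17.3% and larch 17.2%, a maple figure just under mine, and held that “the 60 h tank gains conversion but loses selectivity to back-mixing”.

The simulation gives maple as best, with cedar 14.9%, maple 21.8%, ash 17.3% and larch 17.3%.

Maple at 20.0 h holds 21.8% first product on 54.7% starting material, so m/a is 0.399, below S, and first product there is made 2.04 times as fast as it is used up. The neighbour flask with 2.8 M of reagent reads 24.2% on 20.3%, an m/a of 1.19, above S. Maple has not come to rest at 20.0 h, when 47% of its charged reagent is still unbound. Left until 200 h, maple reads first product 25.6%, starting material 27.8%, bis adduct 37.4% and reagent 0.386% of its own charge.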